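**Plan**
- Retrosynthesis first cuts the depside C(=O)–O bond between the ring A carbonyl and O-4 of ring B, giving a protected ring A benzoic acid and benzyl olivetolate.
- Ring A has oxygen on C2 and C4, the ester carbon on C1 and the 2-oxopentyl arm on C6. Cutting C1–C2 and C5–C6 therefore exposes a 1,1,3-trioxygenated buta-1,3-diene and a 2-ynoate whose β-carbon carries the ketal-masked arm.
- The ynoate triple bond is cut back to an aldehyde (one-carbon homologation) derived from ketalised ethyl 3-oxohexanoate; the diene comes from methyl acetoacetate.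
- Forward: diene (steps 1–2) and ynoate (steps 3–6) are joined by Diels–Alder/aromatisation to make ring A (step 7). O-Benzylation and saponification (steps 8–9) give the acid, which acylates the 4-OH of benzyl olivetolate (steps 10–11); ring B is bought intact as olivetolic acid.
- Ketal hydrolysis and hydrogenolysis (steps 12–13) release the target.
- The target has no stereocentre and no stereogenic double bond; only regiochemistry needs control (diene/ynoate polarity in step 7, hydrogen-bond differentiation of the two phenols in step 11).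

Key step: step 7

Assumptions: olivetolic acid (16) is taken as a purchasable compound. The ketene acetal geometry of diene 4 is drawn Z for definiteness; either isomer would give the same arene.

**Route**

Step 1
Reactants: 1 methyl acetoacetate
Product: 2 methyl (E)-3-methoxybut-2-enoate
Conditions: HC(OMe)3 (1.2 equiv), conc. H2SO4 (cat.), neat, 20 °C; then distillation
Reagents that add atoms: trimethyl orthoformate COC(OC)OC
Why: Acid-catalysed ketalisation of the ketone by the orthoformate followed by loss of methanol on distillation (enol ether formation) should give the conjugated, thermodynamically preferred E enol ether.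

Step 2
Reactants: 2 methyl (E)-3-methoxybut-2-enoate
Product: 4 (1Z)-1,3-dimethoxy-1-(trimethylsilyloxy)buta-1,3-diene, via lithium dienolate 3 (not isolated)
Conditions: LiN(i-Pr)2 (1.1 equiv), THF, −78 °C; then Me3SiCl (1.3 equiv), −78 °C → 20 °C; filtration under Ar, distillation
Reagents that add atoms: chlorotrimethylsilane C[Si](C)(C)Cl
Why: Kinetic γ-deprotonation of the vinylogous ester gives the extended lithium dienolate, which the hard silyl chloride traps on oxygen (silyl ketene acetal formation) to give the 1,1,3-trioxygenated diene.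

Step 3
Reactants: 5 ethyl 3-oxohexanoate
Product: 6 ethyl 2-(2-propyl-1,3-dioxolan-2-yl)acetate
Conditions: HOCH2CH2OH (2 equiv), TsOH·H2O (cat.), toluene, reflux, azeotropic removal of water
Reagents that add atoms: ethylene glycol OCCO
Why: Acid-catalysed ketalisation is selective for the ketone over the ester and masks the carbonyl that would otherwise let a β,γ-alkynyl ketone isomerise to an allene later on.

Step 4
Reactants: 6 ethyl 2-(2-propyl-1,3-dioxolan-2-yl)acetate
Product: 7 2-(2-propyl-1,3-dioxolan-2-yl)acetaldehyde
Conditions: i-Bu2AlH (1.1 equiv), CH2Cl2, −78 °C; MeOH quench, aq. KNaC4H4O6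
Reagents that add atoms: none
Why: Partial reduction of an ester with i-Bu2AlH at −78 °C should stop at the aluminium hemiacetal, helped here by chelation to a ketal oxygen, and release the aldehyde only on work-up.

Step 5
Reactants: 7 2-(2-propyl-1,3-dioxolan-2-yl)acetaldehyde
Product: 8 2-(3,3-dibromoprop-2-en-1-yl)-2-propyl-1,3-dioxolane
Conditions: CBr4 (2 equiv), PPh3 (2 equiv), Zn (2 equiv), CH2Cl2, 20 °C (ylide preformed); then 7, 0 °C → 20 °C
Reagents that add atoms: carbon tetrabromide BrC(Br)(Br)Br
Why: Corey–Fuchs dibromoolefination, a Wittig reaction of Ph3P=CBr2 generated with zinc so that no bromophosphonium salt or HBr threatens the ketal, should convert the aldehyde into the 1,1-dibromoalkene.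

Step 6
Reactants: 8 2-(3,3-dibromoprop-2-en-1-yl)-2-propyl-1,3-dioxolane
Product: 10 methyl 4-(2-propyl-1,3-dioxolan-2-yl)but-2-ynoate, via lithium acetylide 9 (not isolated)
Conditions: n-BuLi (2.1 equiv), THF, −78 °C; then ClCO2Me (1.5 equiv), −78 °C → 0 °C; aq. NH4Cl
Reagents that add atoms: methyl chloroformate COC(=O)Cl
Why: In the second stage of the Corey–Fuchs sequence, bromine–lithium exchange and Fritsch–Buttenberg–Wiechell rearrangement give the alkyne, the second equivalent of n-BuLi forms the acetylide, and C-acylation by the chloroformate gives the ynoate.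

Step 7
Reactants: 4 (1Z)-1,3-dimethoxy-1-(trimethylsilyloxy)buta-1,3-diene; 10 methyl 4-(2-propyl-1,3-dioxolan-2-yl)but-2-ynoate
Product: 13 methyl 2-hydroxy-4-methoxy-6-[(2-propyl-1,3-dioxolan-2-yl)methyl]benzoate, via cyclohexa-1,4-diene cycloadduct 11 (not isolated), via aryl trimethylsilyl ether 12 (not isolated)
Conditions: 4 (2.5 equiv), toluene, 110 °C, sealed tube, Ar; then K2CO3 (0.2 equiv), MeOH, 0 °C → 20 °C; aq. NH4Cl
Reagents that add atoms: none
Why: The electron-rich ketene acetal diene 4 and the electron-poor ynoate 10 should combine in a concerted but strongly asynchronous normal-demand Diels–Alder reaction, the bond from the diene CH2 terminus to the ynoate β-carbon running ahead of the bond from the ketene acetal carbon to the α-carbon, to give cyclohexa-1,4-diene 11. The mixed methyl silyl ketal carbon of 11 lies para to the ring CH2, so 1,4-elimination of methanol (the more basic oxygen departs) gives aryl silyl ether 12, and carbonate-catalysed methanolysis then frees the chelated phenol 13. The closest known reaction type is the Diels–Alder/aromatising elimination of 1,1,3-trioxygenated buta-1,3-dienes with acetylenic esters to give resorcylates. Ring A closes by intermolecular [4+2] cycloaddition, both new ring bonds (C1–C2 and C5–C6 of the arene) forming in the one event, and becomes aromatic by elimination, not by oxidation. No stereocentre survives, since the ketal carbon of 11 forms as a racemate and is flattened on aromatisation. The step needs regioselectivity, which the matched polarity secures (largest diene HOMO coefficient at the CH2 terminus, largest ynoate LUMO coefficient at the β-carbon) so that the ester carbon ends between the C2 oxygen and the side chain, and it needs the ketal to survive, which the neutral thermal conditions and the basic work-up secure.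

Step 8
Reactants: 13 methyl 2-hydroxy-4-methoxy-6-[(2-propyl-1,3-dioxolan-2-yl)methyl]benzoate
Product: 14 methyl 2-(benzyloxy)-4-methoxy-6-[(2-propyl-1,3-dioxolan-2-yl)methyl]benzoate
Conditions: BnBr (1.3 equiv), K2CO3 (2 equiv), DMF, 60 °C
Reagents that add atoms: benzyl bromide BrCc1ccccc1
Why: Williamson etherification of the chelated salicylate phenol masks it for the basic and acylating steps ahead with a group that hydrogenolysis removes at the end.

Step 9
Reactants: 14 methyl 2-(benzyloxy)-4-methoxy-6-[(2-propyl-1,3-dioxolan-2-yl)methyl]benzoate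
Product: 15 2-(benzyloxy)-4-methoxy-6-[(2-propyl-1,3-dioxolan-2-yl)methyl]benzoic acid
Conditions: KOH (excess), aq. DMSO, 90 °C; then 1 M HCl to pH 4 at 0 °C, EtOAc extraction; used promptly
Reagents that add atoms: potassium hydroxide [K+].[OH-]
Why: Saponification of the di-ortho-substituted methyl benzoate needs poorly solvated hydroxide in hot aqueous DMSO, which the ketal, benzyl ether and methyl ether tolerate, and cold mild acidification should spare the ketal.

Step 10
Reactants: 16 olivetolic acid
Product: 17 benzyl 2,4-dihydroxy-6-pentylbenzoate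
Conditions: BnBr (1.1 equiv), KHCO3 (1.2 equiv), DMF, 20 °C
Reagents that add atoms: benzyl bromide BrCc1ccccc1
Why: Carboxylate O-alkylation is selective because KHCO3 deprotonates only the carboxylic acid, leaving both phenols free, and the mild temperature avoids decarboxylation of the β-resorcylic acid.

Step 11
Reactants: 15 2-(benzyloxy)-4-methoxy-6-[(2-propyl-1,3-dioxolan-2-yl)methyl]benzoic acid; 17 benzyl 2,4-dihydroxy-6-pentylbenzoate
Product: 18 benzyl 4-({2-(benzyloxy)-4-methoxy-6-[(2-propyl-1,3-dioxolan-2-yl)methyl]benzoyl}oxy)-2-hydroxy-6-pentylbenzoate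
Conditions: DCC (1.2 equiv), DMAP (0.2 equiv), CH2Cl2, 0 °C → 20 °C
Reagents that add atoms: none
Why: In this Steglich esterification DCC activates the acid as its O-acylisourea, DMAP relays the acyl group, and only the 4-OH of 17 should react because the 2-OH is locked in a hydrogen bond to the neighbouring ester carbonyl and shielded by it.

Step 12
Reactants: 18 benzyl 4-({2-(benzyloxy)-4-methoxy-6-[(2-propyl-1,3-dioxolan-2-yl)methyl]benzoyl}oxy)-2-hydroxy-6-pentylbenzoate
Product: 19 benzyl 4-{[2-(benzyloxy)-4-methoxy-6-(2-oxopentyl)benzoyl]oxy}-2-hydroxy-6-pentylbenzoate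
Conditions: 1 M aq. HCl, THF, 20 °C
Reagents that add atoms: water O
Why: Acid-catalysed ketal hydrolysis in dilute aqueous acid at room temperature should free the ketone while the aryl ester, benzyl ester and benzyl ether, which need far harsher acid, stay intact.

Step 13
Reactants: 19 benzyl 4-{[2-(benzyloxy)-4-methoxy-6-(2-oxopentyl)benzoyl]oxy}-2-hydroxy-6-pentylbenzoate
Product: 20 glomelliferic acid
Conditions: H2 (1 atm), 10% Pd/C, EtOAc, 20 °C
Reagents that add atoms: none
Why: Catalytic hydrogenolysis over Pd/C cleaves the benzyl ether and the benzyl ester in one neutral operation that should leave the depside ester, the ketone and the decarboxylation-prone salicylic acid untouched.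

**Compound list**
1 | methyl acetoacetate | COC(=O)CC(C)=O | starting material
2 | methyl (E)-3-methoxybut-2-enoate | CO/C(C)=C/C(=O)OC | intermediate
3 | lithium 1,3-dimethoxybuta-1,3-dien-1-olate (lithium dienolate) | C=C(OC)/C=C(/OC)O[Li] | intermediate
4 | (1Z)-1,3-dimethoxy-1-(trimethylsilyloxy)buta-1,3-diene | C=C(OC)/C=C(/OC)O[Si](C)(C)C | intermediate
5 | ethyl 3-oxohexanoate | CCCC(=O)CC(=O)OCC | starting material
6 | ethyl 2-(2-propyl-1,3-dioxolan-2-yl)acetate | CCCC1(CC(=O)OCC)OCCO1 | intermediate
7 | 2-(2-propyl-1,3-dioxolan-2-yl)acetaldehyde | CCCC1(CC=O)OCCO1 | intermediate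
8 | 2-(3,3-dibromoprop-2-en-1-yl)-2-propyl-1,3-dioxolane | CCCC1(CC=C(Br)Br)OCCO1 | intermediate
9 | lithium 3-(2-propyl-1,3-dioxolan-2-yl)prop-1-yn-1-ide (lithium acetylide) | CCCC1(CC#C[Li])OCCO1 | intermediate
10 | methyl 4-(2-propyl-1,3-dioxolan-2-yl)but-2-ynoate | CCCC1(CC#CC(=O)OC)OCCO1 | intermediate
11 | methyl 4,6-dimethoxy-2-[(2-propyl-1,3-dioxolan-2-yl)methyl]-6-(trimethylsilyloxy)cyclohexa-1,4-diene-1-carboxylate (racemic cycloadduct) | CCCC1(CC2=C(C(=O)OC)C(OC)(O[Si](C)(C)C)C=C(OC)C2)OCCO1 | intermediate
12 | methyl 4-methoxy-2-[(2-propyl-1,3-dioxolan-2-yl)methyl]-6-(trimethylsilyloxy)benzoate | CCCC1(Cc2cc(OC)cc(O[Si](C)(C)C)c2C(=O)OC)OCCO1 | intermediate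
13 | methyl 2-hydroxy-4-methoxy-6-[(2-propyl-1,3-dioxolan-2-yl)methyl]benzoate | CCCC1(Cc2cc(OC)cc(O)c2C(=O)OC)OCCO1 | intermediate
14 | methyl 2-(benzyloxy)-4-methoxy-6-[(2-propyl-1,3-dioxolan-2-yl)methyl]benzoate | CCCC1(Cc2cc(OC)cc(OCc3ccccc3)c2C(=O)OC)OCCO1 | intermediate
15 | 2-(benzyloxy)-4-methoxy-6-[(2-propyl-1,3-dioxolan-2-yl)methyl]benzoic acid | CCCC1(Cc2cc(OC)cc(OCc3ccccc3)c2C(=O)O)OCCO1 | intermediate
16 | olivetolic acid (2,4-dihydroxy-6-pentylbenzoic acid) | CCCCCc1cc(O)cc(O)c1C(=O)O | starting material
17 | benzyl 2,4-dihydroxy-6-pentylbenzoate | CCCCCc1cc(O)cc(O)c1C(=O)OCc1ccccc1 | intermediate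
18 | benzyl 4-({2-(benzyloxy)-4-methoxy-6-[(2-propyl-1,3-dioxolan-2-yl)methyl]benzoyl}oxy)-2-hydroxy-6-pentylbenzoate | CCCCCc1cc(OC(=O)c2c(OCc3ccccc3)cc(OC)cc2CC2(CCC)OCCO2)cc(O)c1C(=O)OCc1ccccc1 | intermediate
19 | benzyl 4-{[2-(benzyloxy)-4-methoxy-6-(2-oxopentyl)benzoyl]oxy}-2-hydroxy-6-pentylbenzoate | CCCCCc1cc(OC(=O)c2c(OCc3ccccc3)cc(OC)cc2CC(=O)CCC)cc(O)c1C(=O)OCc1ccccc1 | intermediate
20 | glomelliferic acid (2-hydroxy-4-{[2-hydroxy-4-methoxy-6-(2-oxopentyl)benzoyl]oxy}-6-pentylbenzoic acid) | CCCCCc1cc(OC(=O)c2c(O)cc(OC)cc2CC(=O)CCC)cc(O)c1C(=O)O | target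

**Step count and risks**

Total: 13 steps. Longest linear sequence: 10 steps (3, 4, 5, 6, 7, 8, 9, 11, 12, 13) from ethyl 3-oxohexanoate.

The three steps most likely to fail:

1. Step 7. The cycloaddition of a β-alkyl mono-ester alkyne may be slower than thermal decomposition of the diene. The mixed ketal of the cycloadduct may also collapse by loss of trimethylsilanol instead of methanol, which would leave a 2-methyl ether in place of the phenol. The fallback sets out from 2 and uses a diene whose two C1 oxygens are alike, so the aromatising elimination has only one outcome. Saponification of 2 (KOH, aq. MeOH, then cold acidification) would give (E)-3-methoxybut-2-enoic acid F1. Double deprotonation with LiN(i-Pr)2 (2.2 equiv, THF, −78 °C) would give dilithium 3-methoxybuta-1,3-diene-1,1-diolate F2, and Me3SiCl would silylate both oxygens to give 3-methoxy-1,1-bis(trimethylsilyloxy)buta-1,3-diene F3. Heating this more electron-rich diene with ynoate 10 in toluene should give the 6,6-bis(trimethylsilyloxy)cyclohexa-1,4-diene cycloadduct F4, which can only lose trimethylsilanol. The fallback thus comes back to the route at 12, and the methanolysis of step 7 delivers 13.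

2. Step 11. Acyl transfer from the di-ortho-substituted O-acylisourea may be slow enough for O-to-N acyl migration to the N-acylurea to take over, and discrimination between the two phenols of 17 may be incomplete. The fallback sets out from 15 and replaces the one-pot dehydrative coupling by acylation of a preformed phenoxide with a preformed acid chloride. Treatment of 15 with 1-chloro-N,N,2-trimethylprop-1-en-1-amine (CH2Cl2, 0 °C → 20 °C, neutral, so the ketal is not exposed to HCl) should give 2-(benzyloxy)-4-methoxy-6-[(2-propyl-1,3-dioxolan-2-yl)methyl]benzoyl chloride F5. Separately, 17 and NaH (1.0 equiv, THF, 0 °C) should give sodium 4-[(benzyloxy)carbonyl]-3-hydroxy-5-pentylphenolate F6, the more acidic 4-OH being deprotonated while the 2-OH stays hydrogen-bonded. Adding F5 to F6 is a Schotten–Baumann-type acylation and comes back to the route at 18.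

3. Step 5. The β-ketal aldehyde 7 may suffer ketal opening or β-elimination in the Lewis-acidic phosphonium/ZnBr2 medium, and the following double-lithiation stage gives excess base a chance to attack the propargylic CH2. The fallback sets out from 7 and uses a one-carbon homologation under mild base instead. Ohira–Bestmann homologation (dimethyl (1-diazo-2-oxopropyl)phosphonate, K2CO3, MeOH, 0 °C → 20 °C) should give 2-(prop-2-yn-1-yl)-2-propyl-1,3-dioxolane F7. Exactly one equivalent of n-BuLi (THF, −78 °C) would then give acetylide 9, where the fallback comes back to the route, and the methyl chloroformate quench of step 6 delivers 10.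

**Further compounds**
F1 | step 7 | (E)-3-methoxybut-2-enoic acid | CO/C(C)=C/C(=O)O
F2 | step 7 | dilithium 3-methoxybuta-1,3-diene-1,1-diolate | C=C(OC)C=C(O[Li])O[Li]
F3 | step 7 | 3-methoxy-1,1-bis(trimethylsilyloxy)buta-1,3-diene | C=C(OC)C=C(O[Si](C)(C)C)O[Si](C)(C)C
F4 | step 7 | methyl 4-methoxy-2-[(2-propyl-1,3-dioxolan-2-yl)methyl]-6,6-bis(trimethylsilyloxy)cyclohexa-1,4-diene-1-carboxylate | CCCC1(CC2=C(C(=O)OC)C(O[Si](C)(C)C)(O[Si](C)(C)C)C=C(OC)C2)OCCO1
F5 | step 11 | 2-(benzyloxy)-4-methoxy-6-[(2-propyl-1,3-dioxolan-2-yl)methyl]benzoyl chloride | CCCC1(Cc2cc(OC)cc(OCc3ccccc3)c2C(Cl)=O)OCCO1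
F6 | step 11 | sodium 4-[(benzyloxy)carbonyl]-3-hydroxy-5-pentylphenolate | CCCCCc1cc([O-])cc(O)c1C(=O)OCc1ccccc1.[Na+]
F7 | step 5 | 2-(prop-2-yn-1-yl)-2-propyl-1,3-dioxolane | CCCC1(CC#C)OCCO1
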